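The synthesis rests on disconnecting the chain C-2–C-3 bond of the propan-1-one, between the stereogenic carbon and the diarylmethine carbon. The two para-hydroxyphenyl rings make chain C-3 the exocyclic carbon of a latent para-quinone methide. Chain C-2, flanked by the aryl ketone carbonyl and position 3 of the chromone ring, is a readily enolized carbon. A chiral phosphoric acid generates the quinone methide from bis(4-hydroxyphenyl)methanol and steers enantioselective 1,6-addition of the enol of a benzyl-protected 3-(aroylmethyl)chromone. This joins the fragments and sets the only stereocentre in one operation. The precursor ketone comes from an ortho-hydroxyaryl enaminone and a phenacyl bromide; hydrogenolysis finishes the synthesis.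

Key step: step 7

Remark: by CIP analysis the stereocentre (chain C-2) of the target is (S), with priorities C=O > chromen-3-yl > CH(aryl)2 > H; the dextrorotatory natural product is taken to be this enantiomer.

Step 1
Reactants: 1 2',4',6'-trihydroxyacetophenone
Product: 2 1-[2,4-bis(benzyloxy)-6-hydroxyphenyl]ethan-1-one
Conditions: BnBr (2.1 equiv), K2CO3 (2.2 equiv), DMF, rt
Reagents that add atoms: benzyl bromide, BrCc1ccccc1
Why: Williamson etherification should stop at the bis-ether because the remaining ortho hydroxyl is held in a hydrogen bond to the ketone and is the least nucleophilic of the three.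

Step 2
Reactants: 2 1-[2,4-bis(benzyloxy)-6-hydroxyphenyl]ethan-1-one
Product: 3 (E)-1-[2,4-bis(benzyloxy)-6-hydroxyphenyl]-3-(dimethylamino)prop-2-en-1-one
Conditions: N,N-dimethylformamide dimethyl acetal (2 equiv), toluene, 95 °C
Reagents that add atoms: N,N-dimethylformamide dimethyl acetal, COC(OC)N(C)C
Why: Condensation of the acetyl methyl group with the amide acetal (enaminone formation) should give the E-enaminone with the chelated phenol left free.

Step 3
Reactants: 1 2',4',6'-trihydroxyacetophenone
Product: 4 1-[2,4,6-tris(benzyloxy)phenyl]ethan-1-one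
Conditions: BnBr (3.6 equiv), K2CO3 (4 equiv), DMF, 80 °C
Reagents that add atoms: benzyl bromide, BrCc1ccccc1
Why: Exhaustive Williamson etherification under forcing conditions should also cap the chelated ortho hydroxyl.

Step 4
Reactants: 4 1-[2,4,6-tris(benzyloxy)phenyl]ethan-1-one
Product: 5 2-bromo-1-[2,4,6-tris(benzyloxy)phenyl]ethan-1-one
Conditions: CuBr2 (2 equiv), EtOAc/CHCl3, reflux
Reagents that add atoms: CuBr2, [Cu+2].[Br-].[Br-]
Why: Heterogeneous alpha-bromination of an aryl methyl ketone with CuBr2 proceeds through the copper enolate and should brominate the methyl group in preference to the electron-rich ring.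

Step 5
Reactants: 3 (E)-1-[2,4-bis(benzyloxy)-6-hydroxyphenyl]-3-(dimethylamino)prop-2-en-1-one; 5 2-bromo-1-[2,4,6-tris(benzyloxy)phenyl]ethan-1-one (1.3 equiv)
Product: 7 2-[5,7-bis(benzyloxy)-4-oxo-4H-chromen-3-yl]-1-[2,4,6-tris(benzyloxy)phenyl]ethan-1-one, via 2-(dimethylamino)chroman-4-one aminal 6 (not isolated)
Conditions: fac-Ir(ppy)3 (1 mol %), NaHCO3 (2 equiv), degassed MeCN, blue LEDs, rt
Reagents that add atoms: none
Why: In this photoredox domino alpha-alkylation/chromone annulation of an ortho-hydroxyaryl enaminone, the electrophilic phenacyl radical from 5 should add to the nucleophilic enaminone alpha-carbon, the alpha-amino radical is oxidized to an iminium ion that the phenol traps as aminal 6, and loss of dimethylamine gives the chromone with the side chain fixed at position 3.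

Step 6
Reactants: 8 4,4'-dihydroxybenzophenone
Product: 9 bis(4-hydroxyphenyl)methanol
Conditions: NaBH4 (4 equiv), EtOH, 0 °C to 40 °C; aq. NH4Cl to pH 7 at 0 °C; used at once
Reagents that add atoms: none
Why: Borohydride reduction of the diaryl ketone should give the benzhydrol, with excess hydride offsetting deactivation by phenoxide formation and a neutral cold work-up avoiding premature ionization.

Step 7
Reactants: 7 2-[5,7-bis(benzyloxy)-4-oxo-4H-chromen-3-yl]-1-[2,4,6-tris(benzyloxy)phenyl]ethan-1-one; 9 bis(4-hydroxyphenyl)methanol (1.3 equiv, added in portions)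
Product: 11 (2S)-2-[5,7-bis(benzyloxy)-4-oxo-4H-chromen-3-yl]-3,3-bis(4-hydroxyphenyl)-1-[2,4,6-tris(benzyloxy)phenyl]propan-1-one, via para-quinone methide 10 (not isolated)
Conditions: TRIP [3,3'-bis(2,4,6-triisopropylphenyl)-1,1'-binaphthyl-2,2'-diyl hydrogen phosphate] (10 mol %, enantiomer chosen for the 2S ketone), CH2Cl2, 5 Å MS, 0 °C
Reagents that add atoms: none
Why: Proposed new method: the phosphoric acid dehydrates benzhydrol 9 to para-quinone methide 10 and holds it by a hydrogen bond to its carbonyl oxygen, while the phosphoryl oxygen binds the OH of the Z-enol of ketone 7, so that enol carbon C-2 adds in a 1,6-fashion to the exocyclic carbon of 10 and the phenol ring is rearomatized. The closest known reaction types are chiral phosphoric acid-catalysed 1,6-additions of 1,3-dicarbonyl compounds, azlactones and oxindoles to para-quinone methides generated in situ from para-hydroxybenzyl alcohols, and Brønsted acid enol catalysis of alpha-aryl ketones; an acyclic alpha-chromonyl ketone giving a tertiary centre has not been shown. No ring is closed. The new stereocentre C-2 is set by the catalyst, whose 2,4,6-triisopropylphenyl walls are expected to leave the Si face of the enol carbon open, which gives (S); chain C-3 carries two identical aryl groups and is not stereogenic. The step needs C-alkylation at C-2 in preference to Friedel-Crafts attack on the benzyloxy-substituted rings, which is secured because only the enol offers a hydrogen-bond donor to the bifunctional catalyst; it also needs the product not to re-enolize, which the flanking diarylmethyl and 2,6-disubstituted aroyl groups should prevent through allylic strain.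

Step 8
Reactants: 11 (2S)-2-[5,7-bis(benzyloxy)-4-oxo-4H-chromen-3-yl]-3,3-bis(4-hydroxyphenyl)-1-[2,4,6-tris(benzyloxy)phenyl]propan-1-one
Product: 12 (+)-chamaechromone, (2S)-2-(5,7-dihydroxy-4-oxo-4H-chromen-3-yl)-3,3-bis(4-hydroxyphenyl)-1-(2,4,6-trihydroxyphenyl)propan-1-one
Conditions: H2 (1 atm), Pd/C (10 % Pd), EtOAc/MeOH, rt
Reagents that add atoms: none
Why: Hydrogenolysis of the five aryl benzyl ethers under neutral conditions should leave the acidic stereocentre, the chromone double bond and the hindered ketone untouched.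

Compound list
1 | 2',4',6'-trihydroxyacetophenone | CC(=O)c1c(O)cc(O)cc1O | starting material
2 | 1-[2,4-bis(benzyloxy)-6-hydroxyphenyl]ethan-1-one | CC(=O)c1c(O)cc(OCc2ccccc2)cc1OCc1ccccc1 | intermediate
3 | (E)-1-[2,4-bis(benzyloxy)-6-hydroxyphenyl]-3-(dimethylamino)prop-2-en-1-one | CN(C)/C=C/C(=O)c1c(O)cc(OCc2ccccc2)cc1OCc1ccccc1 | intermediate
4 | 1-[2,4,6-tris(benzyloxy)phenyl]ethan-1-one | CC(=O)c1c(OCc2ccccc2)cc(OCc2ccccc2)cc1OCc1ccccc1 | intermediate
5 | 2-bromo-1-[2,4,6-tris(benzyloxy)phenyl]ethan-1-one | O=C(CBr)c1c(OCc2ccccc2)cc(OCc2ccccc2)cc1OCc1ccccc1 | intermediate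
6 | 5,7-bis(benzyloxy)-2-(dimethylamino)-3-{2-oxo-2-[2,4,6-tris(benzyloxy)phenyl]ethyl}chroman-4-one (aminal, diastereomer mixture, not isolated) | CN(C)C1Oc2cc(OCc3ccccc3)cc(OCc3ccccc3)c2C(=O)C1CC(=O)c1c(OCc2ccccc2)cc(OCc2ccccc2)cc1OCc1ccccc1 | intermediate
7 | 2-[5,7-bis(benzyloxy)-4-oxo-4H-chromen-3-yl]-1-[2,4,6-tris(benzyloxy)phenyl]ethan-1-one | O=C(Cc1coc2cc(OCc3ccccc3)cc(OCc3ccccc3)c2c1=O)c1c(OCc2ccccc2)cc(OCc2ccccc2)cc1OCc1ccccc1 | intermediate
8 | 4,4'-dihydroxybenzophenone | O=C(c1ccc(O)cc1)c1ccc(O)cc1 | starting material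
9 | bis(4-hydroxyphenyl)methanol | OC(c1ccc(O)cc1)c1ccc(O)cc1 | intermediate
10 | 4-[(4-hydroxyphenyl)methylidene]cyclohexa-2,5-dien-1-one (para-quinone methide, not isolated) | O=C1C=CC(=Cc2ccc(O)cc2)C=C1 | intermediate
11 | (2S)-2-[5,7-bis(benzyloxy)-4-oxo-4H-chromen-3-yl]-3,3-bis(4-hydroxyphenyl)-1-[2,4,6-tris(benzyloxy)phenyl]propan-1-one | O=C(c1c(OCc2ccccc2)cc(OCc2ccccc2)cc1OCc1ccccc1)[C@H](c1coc2cc(OCc3ccccc3)cc(OCc3ccccc3)c2c1=O)C(c1ccc(O)cc1)c1ccc(O)cc1 | intermediate
12 | (+)-chamaechromone, (2S)-2-(5,7-dihydroxy-4-oxo-4H-chromen-3-yl)-3,3-bis(4-hydroxyphenyl)-1-(2,4,6-trihydroxyphenyl)propan-1-one | O=C(c1c(O)cc(O)cc1O)[C@H](c1coc2cc(O)cc(O)c2c1=O)C(c1ccc(O)cc1)c1ccc(O)cc1 | target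

Total step count: 8
Longest linear sequence: 5 steps (steps 1, 2, 5, 7, 8)

Steps most likely to fail

Step 7 (Proposed new method). Three processes may defeat it:
- Friedel-Crafts attack of the quinone methide on the benzyloxy-rich rings, or its self-condensation, may outrun the enol addition.
- Enolization of 7 may be too slow under the weak acid.
- Facial discrimination may be poor. The TRIP enantiomer that leads to 11 is identified by a test reaction.

The fallback uses known chemistry, sets out from 7 and 8 and comes back at 12. Ketone 7 is converted with TBSOTf and Et3N in CH2Cl2 at 0 °C into its (Z)-tert-butyldimethylsilyl enol ether F1. In parallel 8 is benzylated (BnBr, K2CO3, DMF) to bis[4-(benzyloxy)phenyl]methanone F2, which NaBH4 reduces to bis[4-(benzyloxy)phenyl]methanol F3. A Mukaiyama-type SN1 alkylation of F1 with F3 under InCl3 catalysis in CH2Cl2 at rt should give the racemic heptabenzyl ketone F4, since the silyl enol ether is far more nucleophilic than the arene rings. Preparative HPLC on a chiral stationary phase then supplies the (S)-enantiomer F5, and its hydrogenolysis (H2, Pd/C, EtOAc/MeOH) should give 12.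

Step 5. Three processes may divert it:
- A 1,6-hydrogen shift from an ortho benzyloxy CH2 group may quench the phenacyl radical before it adds.
- The phenol may be O-alkylated by 5.
- Liberated dimethylamine may consume 5.

The fallback sets out from 3 and comes back at 7. Enaminone 3 is cyclized with iodine in CHCl3 at rt to 5,7-bis(benzyloxy)-3-iodo-4H-chromen-4-one F6. F6 is then joined to ketone 4 by palladium-catalysed ketone alpha-arylation (Pd2(dba)3, Xantphos, K3PO4, toluene, 80 °C), which should give 7.

Step 8. Three processes may spoil it: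
- Prolonged exposure may saturate the pyranone C2–C3 double bond or reduce the ketone.
- Cleavage of the five ethers may stay incomplete.
- Once the phenols are free, configuration may be lost through enolization or reversible retro-1,6-addition.

The fallback sets out from 11 and comes back at 12. Non-reductive Lewis-acid debenzylation with BCl3 and pentamethylbenzene as cation scavenger in CH2Cl2 at −78 °C, followed by a cold methanol quench, should give 12 directly; this fallback makes no new compound (F0).

Further compounds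
F1 | step 7 | (Z)-tert-butyldimethylsilyl enol ether of 7, 5,7-bis(benzyloxy)-3-{(Z)-2-[(tert-butyldimethylsilyl)oxy]-2-[2,4,6-tris(benzyloxy)phenyl]ethenyl}-4H-chromen-4-one | CC(C)(C)[Si](C)(C)O/C(=C\c1coc2cc(OCc3ccccc3)cc(OCc3ccccc3)c2c1=O)c1c(OCc2ccccc2)cc(OCc2ccccc2)cc1OCc1ccccc1
F2 | step 7 | bis[4-(benzyloxy)phenyl]methanone | O=C(c1ccc(OCc2ccccc2)cc1)c1ccc(OCc2ccccc2)cc1
F3 | step 7 | bis[4-(benzyloxy)phenyl]methanol | OC(c1ccc(OCc2ccccc2)cc1)c1ccc(OCc2ccccc2)cc1
F4 | step 7 | racemic 2-[5,7-bis(benzyloxy)-4-oxo-4H-chromen-3-yl]-3,3-bis[4-(benzyloxy)phenyl]-1-[2,4,6-tris(benzyloxy)phenyl]propan-1-one | O=C(c1c(OCc2ccccc2)cc(OCc2ccccc2)cc1OCc1ccccc1)C(c1coc2cc(OCc3ccccc3)cc(OCc3ccccc3)c2c1=O)C(c1ccc(OCc2ccccc2)cc1)c1ccc(OCc2ccccc2)cc1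
F5 | step 7 | (2S)-2-[5,7-bis(benzyloxy)-4-oxo-4H-chromen-3-yl]-3,3-bis[4-(benzyloxy)phenyl]-1-[2,4,6-tris(benzyloxy)phenyl]propan-1-one | O=C(c1c(OCc2ccccc2)cc(OCc2ccccc2)cc1OCc1ccccc1)[C@H](c1coc2cc(OCc3ccccc3)cc(OCc3ccccc3)c2c1=O)C(c1ccc(OCc2ccccc2)cc1)c1ccc(OCc2ccccc2)cc1
F6 | step 5 | 5,7-bis(benzyloxy)-3-iodo-4H-chromen-4-one | O=c1c(I)coc2cc(OCc3ccccc3)cc(OCc3ccccc3)c12
F0 | step 8 | none | none
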